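## Structural features

17 is a 3,4-disubstituted γ-butyrolactone of the dibenzylbutyrolactone lignan class: one five-membered lactone and two benzene rings, each joined to the lactone through a single CH2 group. C3, α to the carbonyl, carries the 4-hydroxy-3-methoxybenzyl group (ring A), and C4, next to the ring CH2–O (C5), carries the 4-hydroxy-3,5-dimethoxybenzyl group (ring B). C3 and C4 are adjacent stereocentres, both R, with the two benzyl groups trans. C3 is enolisable, so base can correct it but also scramble it, whereas C4 is not acidic and cannot be repaired once set. The two free phenols are electron rich, sensitive to oxidants and incompatible with organometallic reagents, and the lactone does not tolerate hydroxide or an excess of hard nucleophiles. The real difficulty is therefore the absolute configuration at C4 and the unambiguous placement of two very similar aryl groups on C3 and C4. The key step exploits the C4–CH2–aryl(ring B) unit flanked by C5H2–O1 and C3: this is the pattern left when an aryl nucleophile opens C6 of a 3-oxabicyclo[3.1.0]hexan-2-one, whose ring-fusion carbon becomes C4. With C4 fixed, C3 follows from anti alkylation of the lactone enolate.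

## Logic of the disconnections

17 to 16: the two phenolic O–CH2Ph bonds are cut. Both phenols must be masked through the magnesium, copper, hot chloride and amide-base steps, and one kind of mask on both allows a single final unmasking. The skeleton is unchanged, but all the polar chemistry before it becomes possible. The forward step must be a neutral hydrogenolysis that spares the lactone C–O bonds and the aryl methyl ethers and does not epimerise C3.

16 to 12 and 14: the C3–CH2(ring A) bond is cut. C3 is the natural enolate carbon, and the C4 substituent of 12 directs an incoming electrophile to the opposite face. The cut halves the molecule, removes one stereocentre, and places ring A on C3 without ambiguity. The forward step must be a kinetic mono-alkylation with high anti selectivity.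

14 to 13: the C–Br bond is traced to the C–OH bond of a purchasable benzylic alcohol. The demand is a mild bromination that leaves the benzyl aryl ether intact, with the bromide used fresh.

12 to 10: a methoxycarbonyl group is added back on C3. This ester is what activates the cyclopropane for the key step, so it must be present in 10 and removed afterwards. It is taken off before ring A is introduced, so that C3 is set by a kinetically controlled alkylation and not by the protonation of a decarboxylation enolate, whose facial preference is uncertain. The forward step requires chloride to attack the ester methyl group in preference to the lactone CH2 and leaves C4 untouched.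

10 to 5 and 8: the CH2–aryl(ring B) bond is cut and the CH2 is reconnected to C3, which gives the cyclopropane of 5. The cut removes the whole of ring B as a simple aryl metal reagent and traces C4 to the ring-fusion carbon of a small bicyclic lactone of defined configuration. The forward step must attack the cyclopropane CH2 and not the ring-fusion carbon or a carbonyl group.

5 to 1 and 2: the bonds C1–C6, C1–C5 and O3–C2 of 5 are cut. All three form in one operation from a malonate and a three-carbon epoxide, and the only stereocentre that matters is taken from the chiral pool. The forward step requires the malonate to open the epoxide before it displaces chloride, because the other order leads to the enantiomer.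

8 to 7 to 6: the C–Mg bond is traced to the C–Br bond of 7 and the O–CH2Ph bond of 7 to the phenol 6. Both are functional-group changes on a purchasable bromophenol. The demand is clean magnesium insertion into an electron-rich aryl bromide without homocoupling.

## Other disconnections considered

Alternative 1: The O1–C5 bond of the monobenzyl lactone is cut, leading to the achiral 3-[4-(benzyloxy)-3,5-dimethoxybenzyl]cyclobutan-1-one A1. In the forward direction a chiral phosphoric acid with aqueous hydrogen peroxide, or a Baeyer–Villiger monooxygenase, would insert oxygen into one of the two enantiotopic acyl bonds of A1 and give (4R)-4-[4-(benzyloxy)-3,5-dimethoxybenzyl]dihydrofuran-2(3H)-one A2, which is identical with 12.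
- In its favour: the stereocentre is created catalytically from an achiral ketone, the oxidant is cheap, and no organometallic reagent or cryogenic step is needed.
- Against it here: the only group that distinguishes the two migrating CH2 groups is a flexible arylmethyl substituent one carbon away from the ring, so high enantiotopic discrimination is harder to expect than for 3-aryl cyclobutanones. The very electron-rich arene must also survive a peracid-type oxidant under Brønsted acid, and the sense of induction would have to be established for the catalyst chosen.
- Comparison: in structure the two plans are equal, since both arrive at the same lactone and share the endgame of steps 7 and 8. In mechanism the alternative relies on catalyst control in a Criegee-type migration, while the chosen plan takes C4 from 1 with a predictable absolute configuration, which is the safer of the two. In step economy the alternative is equal or one step better up to this lactone, if A1 is reached by a ketene cycloaddition–dechlorination sequence from the matching allylarene, and it is better in reagent economy.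

Alternative 2: The C3–C4 bond is cut, leading to the ester (2S,3Z)-5-[4-(benzyloxy)-3,5-dimethoxyphenyl]pent-3-en-2-yl 3-[4-(benzyloxy)-3-methoxyphenyl]propanoate A3. In the forward direction LiN(i-Pr)2 and Me3SiCl in THF would give the silyl ketene acetal with the α-substituent trans to the silyloxy group. A chair transition state with the carbinol methyl group equatorial and the Z substituent axial would then give the syn acid (2R,3S,4E)-2-[4-(benzyloxy)-3-methoxybenzyl]-3-[4-(benzyloxy)-3,5-dimethoxybenzyl]hex-4-enoic acid A4. Oxidative cleavage of the propenyl group, reduction and lactonisation would lead from A4 to 16.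
- In its favour: the central C3–C4 bond and both stereocentres would form in one pericyclic event with a well-understood transfer of chirality, and the two aryl halves are joined through a simple ester.
- Against it here: an enantiopure Z-configured secondary allylic alcohol must be built first (alkyne benzylation, then semihydrogenation over Pd/CaCO3 poisoned with Pb(OAc)2). The diastereoselectivity depends on both the enolate geometry and the chair preference, which is weaker for Z-alkenes. The propenyl group must then be degraded to CH2–O in the presence of two oxidation-prone arenes.
- Comparison: in structure the alternative is the better, because it makes the ring-to-ring bond and both centres together, whereas the chosen plan sets C4 and C3 in separate events. In mechanism both are substrate controlled and predictable, so they are equal on that point. In step economy the alternative is clearly longer, by roughly three to four operations, and carries a risky oxidative cleavage that the chosen plan avoids.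

Alternative 3: The C4–C(benzylic) and C3–CH2 bonds are both cut, leading to (5R)-5-(l-menthyloxy)furan-2(5H)-one A5, 2-[4-(benzyloxy)-3,5-dimethoxyphenyl]-1,3-dithiane A6 and the bromide 14. In the forward direction A6, lithiated with n-BuLi, would add to C4 of A5 anti to the menthyloxy group. The resulting enolate would be benzylated at C3 by 14 anti to the new C4 substituent, giving the 3,4-trans-4,5-trans adduct A7. Desulfurisation with Raney Ni, reductive removal of the menthyloxy acetal (which turns C5 into CH2) and hydrogenolysis would complete the synthesis.
- In its favour: two skeletal bonds and both stereocentres would be made in one flask with reliable trans,trans control from a crystalline auxiliary-bearing butenolide, and both aryl groups arrive as simple building blocks.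
- Against it here: a stoichiometric auxiliary must be carried and removed, two extra steps are spent on erasing sulfur and the acetal, a large excess of Raney Ni and a cryogenic organolithium step are needed, and the acetal carbon has to be corrected in oxidation level.
- Comparison: in structure the alternative is the better, since its key step builds far more of the molecule than the chosen one. In mechanism the stereocontrol is equal, because the chosen plan likewise relies on anti addition to a five-membered enolate for C3. In step economy the two are about equal once the preparation of A6 and the removal steps are counted. The chosen plan is better in waste and in using a catalytic metal with a chiral-pool epoxide.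

Key step: step 4

Remark: C3 of 10 is a configurationally labile malonate-type centre; 10 is written as the trans (3S,4R) isomer expected to predominate, and this centre is erased in step 5.

Remark: (R)-configured 1 leads to (1S,5R)-5, and from there to 4R in 10, 12, 16 and 17, only if the malonate opens the epoxide before chloride is displaced; the protic alkoxide conditions of step 1 are chosen for that order.

Remark: 13, the O-benzylated and reduced form of vanillin, is taken as a purchasable starting material; otherwise it would cost two routine steps from vanillin.

## Route

Step 1
Reactants: 1 (R)-epichlorohydrin; 2 dimethyl malonate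
Product: 5 methyl (1S,5R)-2-oxo-3-oxabicyclo[3.1.0]hexane-1-carboxylate, via epoxy malonate 3 (not isolated), via cyclopropyl carbinol 4 (not isolated)
Conditions: NaOMe (1.0 equiv), MeOH, 0 °C to reflux; AcOH quench
Reagents that add atoms: none
Why: Tandem epoxide opening, Payne-type epoxide re-formation with loss of chloride, 3-exo-tet cyclopropanation and lactonisation: the malonate anion opens 1 at its epoxide CH2, the alkoxide closes to 3, and the malonate carbanion of 3 opens the new epoxide at the stereocentre with inversion to give 4, whose alkoxide lactonises onto the cis ester. C5 of 5 is the former C2 of 1, and C1 is fixed by the obligatory cis ring fusion.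

Step 2
Reactants: 6 4-bromo-2,6-dimethoxyphenol
Product: 7 2-(benzyloxy)-5-bromo-1,3-dimethoxybenzene
Conditions: BnBr, K2CO3, DMF, 60 °C
Reagents that add atoms: benzyl bromide, BrCc1ccccc1
Why: Williamson ether synthesis on a phenoxide; the benzyl ether is inert to magnesium, cuprates, hot LiCl and amide bases and leaves together with the second benzyl group in step 8.

Step 3
Reactants: 7 2-(benzyloxy)-5-bromo-1,3-dimethoxybenzene
Product: 8 [4-(benzyloxy)-3,5-dimethoxyphenyl]magnesium bromide (THF solution, titrated and used directly)
Conditions: Mg turnings, LiCl, I2 (cat.), THF, 25–45 °C
Reagents that add atoms: magnesium, [Mg]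
Why: Oxidative insertion of magnesium into the aryl C–Br bond (Grignard formation); LiCl keeps the electron-rich aryl reagent in solution and speeds insertion, and the ether groups are spectators.

Step 4
Reactants: 5 methyl (1S,5R)-2-oxo-3-oxabicyclo[3.1.0]hexane-1-carboxylate; 8 [4-(benzyloxy)-3,5-dimethoxyphenyl]magnesium bromide
Product: 10 methyl (3S,4R)-4-[4-(benzyloxy)-3,5-dimethoxybenzyl]-2-oxotetrahydrofuran-3-carboxylate, via bromomagnesium enolate 9 (not isolated)
Conditions: CuI (10 mol %), THF, −40 to −20 °C, slow addition of 8 (1.3 equiv); then 1 M HCl, 0 °C
Reagents that add atoms: none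
Why: Transmetalation of 8 to CuI gives a magnesium diarylcuprate of monovalent copper, which attacks the unsubstituted cyclopropane carbon C6 of 5 from the rear of the C1–C6 bond (oxidative addition to a trivalent copper alkyl, then reductive elimination), so the aryl–CH2 bond forms as C1–C6 breaks. The electrons of the broken bond end in the doubly stabilised bromomagnesium enolate 9, the copper catalyst is released for the next turnover, and protonation on work-up gives 10. The closest known reaction type is the copper-catalysed homoconjugate addition of Grignard reagents to cyclopropane-1,1-dicarboxylates and to alkyl 2-oxo-3-oxabicyclo[3.1.0]hexane-1-carboxylates. No ring is closed: the three-membered ring is opened and the five-membered lactone is kept. No stereocentre of consequence is created, because C4 of 10 is C5 of 5, none of whose bonds takes part, so its configuration is carried over from 1; C3 settles trans to the new arylmethyl group on protonation and is erased in step 5. The step needs regioselectivity for C6 over the ring-fusion carbon C5, which is secured by the primary, unhindered nature of C6 and by the fact that attack at C5 would hit a secondary carbon and give a six-membered lactone. It also needs chemoselectivity for ring opening over carbonyl addition, which is secured by the faster copper-mediated pathway at low temperature with slow addition of 8 and by the product staying masked as the unreactive enolate 9 until the quench. The benzyl ether and the methoxy groups of 8 are inert under these conditions.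

Step 5
Reactants: 10 methyl (3S,4R)-4-[4-(benzyloxy)-3,5-dimethoxybenzyl]-2-oxotetrahydrofuran-3-carboxylate
Product: 12 (4R)-4-[4-(benzyloxy)-3,5-dimethoxybenzyl]dihydrofuran-2(3H)-one, via lithium carboxylate 11 (not isolated)
Conditions: LiCl (2.5 equiv), H2O (2 equiv), DMSO, 140 °C
Reagents that add atoms: none
Why: Krapcho dealkoxycarbonylation: chloride demethylates the ester by SN2 attack at the methyl group, which is faster than attack at the β-branched lactone CH2, and carboxylate 11 loses CO2 to a lactone enolate that water protonates. C3 becomes CH2, and C4 is neither acidic nor involved, so its configuration is kept.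

Step 6
Reactants: 13 [4-(benzyloxy)-3-methoxyphenyl]methanol
Product: 14 1-(benzyloxy)-4-(bromomethyl)-2-methoxybenzene
Conditions: PBr3 (0.4 equiv), Et2O, 0 °C; used at once
Reagents that add atoms: phosphorus tribromide, BrP(Br)Br
Why: Conversion of a benzylic alcohol into the bromide through its phosphite ester and SN2 displacement by bromide; the low temperature and short contact time protect the benzyl aryl ether and the labile electron-rich bromide.

Step 7
Reactants: 12 (4R)-4-[4-(benzyloxy)-3,5-dimethoxybenzyl]dihydrofuran-2(3H)-one; 14 1-(benzyloxy)-4-(bromomethyl)-2-methoxybenzene
Product: 16 (3R,4R)-3-[4-(benzyloxy)-3-methoxybenzyl]-4-[4-(benzyloxy)-3,5-dimethoxybenzyl]dihydrofuran-2(3H)-one, via lithium enolate 15 (not isolated)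
Conditions: LiN(SiMe3)2 (1.05 equiv), THF, −78 °C; then 14 (1.1 equiv), DMPU, −78 to −40 °C; aq NH4Cl
Reagents that add atoms: none
Why: Kinetic lactone enolate alkylation: the planar lithium enolate 15 is attacked by the benzylic bromide on the face opposite the C4 arylmethyl group, so the new C3 substituent is placed trans and C3 is set as R by 1,2-induction from C4. Low temperature and a slight excess of 14 keep proton exchange, and with it double alkylation or epimerisation, in check.

Step 8
Reactants: 16 (3R,4R)-3-[4-(benzyloxy)-3-methoxybenzyl]-4-[4-(benzyloxy)-3,5-dimethoxybenzyl]dihydrofuran-2(3H)-one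
Product: 17 (3R,4R)-3-(4-hydroxy-3-methoxybenzyl)-4-(4-hydroxy-3,5-dimethoxybenzyl)dihydrofuran-2(3H)-one
Conditions: H2 (1 atm), 10% Pd/C, EtOAc–MeOH, rt
Reagents that add atoms: none
Why: Catalytic hydrogenolysis of both benzyl aryl ethers; the conditions are neutral, so the lactone, the aryl methyl ethers and the C3 configuration are not affected.

## Compound list

1 | (R)-epichlorohydrin, (2R)-2-(chloromethyl)oxirane | ClC[C@H]1CO1 | starting material
2 | dimethyl malonate | COC(=O)CC(=O)OC | starting material
3 | dimethyl 2-{[(2R)-oxiran-2-yl]methyl}propanedioate (present as its sodium enolate) | COC(=O)C(C(=O)OC)C[C@@H]1CO1 | intermediate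
4 | dimethyl (2R)-2-(hydroxymethyl)cyclopropane-1,1-dicarboxylate (present as its sodium alkoxide) | OC[C@@H]1CC1(C(=O)OC)C(=O)OC | intermediate
5 | methyl (1S,5R)-2-oxo-3-oxabicyclo[3.1.0]hexane-1-carboxylate | O=C1OC[C@@H]2C[C@]12C(=O)OC | intermediate
6 | 4-bromo-2,6-dimethoxyphenol | COc1cc(Br)cc(OC)c1O | starting material
7 | 2-(benzyloxy)-5-bromo-1,3-dimethoxybenzene | COc1cc(Br)cc(OC)c1OCc1ccccc1 | intermediate
8 | [4-(benzyloxy)-3,5-dimethoxyphenyl]magnesium bromide | COc1cc([Mg]Br)cc(OC)c1OCc1ccccc1 | intermediate
9 | methyl (4R)-4-[4-(benzyloxy)-3,5-dimethoxybenzyl]-2-[(bromomagnesio)oxy]-4,5-dihydrofuran-3-carboxylate (bromomagnesium enolate of 10) | COC(=O)C1=C(O[Mg]Br)OC[C@@H]1Cc1cc(OC)c(OCc2ccccc2)c(OC)c1 | intermediate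
10 | methyl (3S,4R)-4-[4-(benzyloxy)-3,5-dimethoxybenzyl]-2-oxotetrahydrofuran-3-carboxylate (trans) | COC(=O)[C@H]1C(=O)OC[C@@H]1Cc1cc(OC)c(OCc2ccccc2)c(OC)c1 | intermediate
11 | lithium (3S,4R)-4-[4-(benzyloxy)-3,5-dimethoxybenzyl]-2-oxotetrahydrofuran-3-carboxylate | [Li+].[O-]C(=O)[C@H]1C(=O)OC[C@@H]1Cc1cc(OC)c(OCc2ccccc2)c(OC)c1 | intermediate
12 | (4R)-4-[4-(benzyloxy)-3,5-dimethoxybenzyl]dihydrofuran-2(3H)-one | O=C1C[C@@H](Cc2cc(OC)c(OCc3ccccc3)c(OC)c2)CO1 | intermediate
13 | [4-(benzyloxy)-3-methoxyphenyl]methanol | COc1cc(CO)ccc1OCc1ccccc1 | starting material
14 | 1-(benzyloxy)-4-(bromomethyl)-2-methoxybenzene | COc1cc(CBr)ccc1OCc1ccccc1 | intermediate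
15 | lithium enolate of 12, lithium (4R)-4-[4-(benzyloxy)-3,5-dimethoxybenzyl]-4,5-dihydrofuran-2-olate | [Li]OC1=C[C@@H](Cc2cc(OC)c(OCc3ccccc3)c(OC)c2)CO1 | intermediate
16 | (3R,4R)-3-[4-(benzyloxy)-3-methoxybenzyl]-4-[4-(benzyloxy)-3,5-dimethoxybenzyl]dihydrofuran-2(3H)-one | COc1cc(C[C@H]2C(=O)OC[C@@H]2Cc2cc(OC)c(OCc3ccccc3)c(OC)c2)ccc1OCc1ccccc1 | intermediate
17 | (3R,4R)-3-(4-hydroxy-3-methoxybenzyl)-4-(4-hydroxy-3,5-dimethoxybenzyl)dihydrofuran-2(3H)-one | COc1cc(C[C@H]2C(=O)OC[C@@H]2Cc2cc(OC)c(O)c(OC)c2)ccc1O | target

## Step count and risk

Total step count: 8. Longest linear sequence: 6 steps (steps 2, 3, 4, 5, 7 and 8, from 6 to 17). Steps 1 and 6 are side branches of one step each.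

Least certain steps:

Step 4 (key step). The most likely failure is direct addition of the aryl magnesium reagent to the ester or lactone carbonyl before it is transferred to copper, together with copper-induced homocoupling of the electron-rich aryl group; both would consume 5 or 8 without opening the cyclopropane. The fallback abandons the cyclopropane and builds the same C4 centre by asymmetric hydrogenation. It sets out from 8 and returns at 12.
- Formylation of 8 with DMF would give 4-(benzyloxy)-3,5-dimethoxybenzaldehyde F1.
- Stobbe condensation with dimethyl succinate (NaOMe, MeOH) would give (3E)-4-[4-(benzyloxy)-3,5-dimethoxyphenyl]-3-(methoxycarbonyl)but-3-enoic acid F2.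
- Hydrogenation over [Rh(cod)2]BF4 with a chiral bisphosphine of the hand that delivers the R acid would give (3R)-4-[4-(benzyloxy)-3,5-dimethoxyphenyl]-3-(methoxycarbonyl)butanoic acid F3.
- Reduction of the ester group of its potassium salt (CaCl2, NaBH4, EtOH) and acid-induced ring closure would then give 12.

Step 7. The likely failures are proton exchange between product and enolate, leading to a second benzylation at C3, and loss of the labile electron-rich bromide by self-condensation before it is consumed. The fallback uses the ester of 10 as the activating group. It sets out from 10 (before step 5) and 14 and returns at 16.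
- K2CO3 in acetone would give methyl (3R,4R)-3-[4-(benzyloxy)-3-methoxybenzyl]-4-[4-(benzyloxy)-3,5-dimethoxybenzyl]-2-oxotetrahydrofuran-3-carboxylate F4 by a mono-alkylation that cannot over-run.
- LiCl in wet DMSO at 150 °C would then remove the ester, and equilibration of the crude lactone with DBU in toluene would move C3 to the more stable trans arrangement of 16.
- The price is that C3 then rests on thermodynamic and not kinetic control.

Step 3. The likely failures are sluggish initiation of the electron-rich aryl bromide and Wurtz-type homocoupling during a slow insertion. The fallback replaces insertion by exchange. It sets out from 7 and returns at 8: n-BuLi in THF at −78 °C would give [4-(benzyloxy)-3,5-dimethoxyphenyl]lithium F5 by bromine–lithium exchange, and MgBr2·OEt2 would convert it into 8.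

Step 1. The likely failure is partial loss of enantiomeric purity through competing direct displacement of chloride by the malonate, which leads to the mirror-image lactone, along with oligomerisation of 1. The fallback makes the displacement pathway the only one and changes the hand of the electrophile. It sets out from 2 and returns at 3: the sodium salt of 2 (NaH, THF, −20 °C) would displace the sulfonate of [(2S)-oxiran-2-yl]methyl trifluoromethanesulfonate F6, made from commercial (R)-glycidol and Tf2O, to give 3 directly. NaOMe in MeOH would then carry 3 through 4 to 5 as in the main route.

## Further compounds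

F1 | step 4 | 4-(benzyloxy)-3,5-dimethoxybenzaldehyde | COc1cc(C=O)cc(OC)c1OCc1ccccc1
F2 | step 4 | (3E)-4-[4-(benzyloxy)-3,5-dimethoxyphenyl]-3-(methoxycarbonyl)but-3-enoic acid | COC(=O)/C(CC(=O)O)=C/c1cc(OC)c(OCc2ccccc2)c(OC)c1
F3 | step 4 | (3R)-4-[4-(benzyloxy)-3,5-dimethoxyphenyl]-3-(methoxycarbonyl)butanoic acid | COC(=O)[C@H](Cc1cc(OC)c(OCc2ccccc2)c(OC)c1)CC(=O)O
F4 | step 7 | methyl (3R,4R)-3-[4-(benzyloxy)-3-methoxybenzyl]-4-[4-(benzyloxy)-3,5-dimethoxybenzyl]-2-oxotetrahydrofuran-3-carboxylate | COC(=O)[C@]1(Cc2ccc(OCc3ccccc3)c(OC)c2)C(=O)OC[C@@H]1Cc1cc(OC)c(OCc2ccccc2)c(OC)c1
F5 | step 3 | [4-(benzyloxy)-3,5-dimethoxyphenyl]lithium | [Li]c1cc(OC)c(OCc2ccccc2)c(OC)c1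
F6 | step 1 | [(2S)-oxiran-2-yl]methyl trifluoromethanesulfonate | FC(F)(F)S(=O)(=O)OC[C@@H]1CO1
A1 | alternative 1 | 3-[4-(benzyloxy)-3,5-dimethoxybenzyl]cyclobutan-1-one | O=C1CC(Cc2cc(OC)c(OCc3ccccc3)c(OC)c2)C1
A2 | alternative 1 | (4R)-4-[4-(benzyloxy)-3,5-dimethoxybenzyl]dihydrofuran-2(3H)-one | O=C1C[C@@H](Cc2cc(OC)c(OCc3ccccc3)c(OC)c2)CO1
A3 | alternative 2 | (2S,3Z)-5-[4-(benzyloxy)-3,5-dimethoxyphenyl]pent-3-en-2-yl 3-[4-(benzyloxy)-3-methoxyphenyl]propanoate | COc1cc(CCC(=O)O[C@@H](C)/C=C\Cc2cc(OC)c(OCc3ccccc3)c(OC)c2)ccc1OCc1ccccc1
A4 | alternative 2 | (2R,3S,4E)-2-[4-(benzyloxy)-3-methoxybenzyl]-3-[4-(benzyloxy)-3,5-dimethoxybenzyl]hex-4-enoic acid | OC(=O)[C@H](Cc1ccc(OCc2ccccc2)c(OC)c1)[C@@H](Cc1cc(OC)c(OCc2ccccc2)c(OC)c1)/C=C/C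
A5 | alternative 3 | (5R)-5-{[(1R,2S,5R)-5-methyl-2-(propan-2-yl)cyclohexyl]oxy}furan-2(5H)-one | O=C1O[C@@H](O[C@@H]2C[C@H](C)CC[C@H]2C(C)C)C=C1
A6 | alternative 3 | 2-[4-(benzyloxy)-3,5-dimethoxyphenyl]-1,3-dithiane | COc1cc(C2SCCCS2)cc(OC)c1OCc1ccccc1
A7 | alternative 3 | 3,4-trans-4,5-trans-3-[4-(benzyloxy)-3-methoxybenzyl]-4-{2-[4-(benzyloxy)-3,5-dimethoxyphenyl]-1,3-dithian-2-yl}-5-(l-menthyloxy)dihydrofuran-2(3H)-one | COc1cc(C[C@H]2C(=O)O[C@@H](O[C@@H]3C[C@H](C)CC[C@H]3C(C)C)[C@@H]2C2(SCCCS2)c2cc(OC)c(OCc3ccccc3)c(OC)c2)ccc1OCc1ccccc1
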